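## Retrosynthetic overview

1. The target comes from triol 22 by acylation of the equatorial 2α-OH. The 2α,3α-diol comes from a ring A silyl enol ether at C2=C3 by Rubottom oxidation and bulky-hydride reduction.
2. Ring B (C9–C10 bond, C7=C8) comes from an Ireland–Claisen ring contraction of a six-membered lactone C20(=O)–O–C7. The O–C7 bond is temporary: it relays the C7 configuration to C9 and C10 and releases C20 as a carboxyl group.
3. Ring A (C1–C10 and C4–C5) comes from a double Michael (formal [4+2]) reaction. The lithium dienolate of 4-methylpent-1-en-3-one supplies C1–C4 with the gem-dimethyl carbon; the C5=C10 bond of the unsaturated lactone is the acceptor.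
4. Enabling feature: C20 (on C10) and C7 (ring B) are 1,5-related across C10–C5–C6, so a C20 carbonyl can be tied to C7 through oxygen as an unsaturated δ-lactone. This activates C5=C10 and differentiates its faces. The C2/C3 oxygens next to C4 map onto the enolate oxygen of the C1–C4 unit.
5. Lactone 7 comes from (R)-linalool (C7–C9, C11–C17 and the C13 stereocentre) by allylic oxidation, asymmetric allylation and acrylate ring-closing metathesis. Ring order: temporary lactone, then ring A, then ring B.

Key step: step 8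

Assumption: labdane numbering (C1–C20; ring A = C1–C5, C10; ring B = C5–C10) is used for every intermediate, and (R)-(−)-linalool and 4-methylpent-1-en-3-one are taken as purchasable.

## Route

Step 1
Reactants: 1 (R)-(−)-linalool
Product: 2 (R)-linalool triethylsilyl ether
Conditions: Et3SiOTf, 2,6-lutidine, CH2Cl2, −78 to 0 °C
Reagents that add atoms: triethylsilyl triflate, CC[Si](CC)(CC)OS(=O)(=O)C(F)(F)F
Why: Base-buffered O-silylation of the tertiary allylic alcohol with a silyl triflate should proceed without allylic ionisation and carries the chiral-pool C13 (R) centre forward untouched.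

Step 2
Reactants: 2 (R)-linalool triethylsilyl ether
Product: 3 (2E,6R)-2,6-dimethyl-6-(triethylsilyloxy)octa-2,7-dien-1-ol
Conditions: SeO2 (0.3 equiv), t-BuOOH, salicylic acid (cat.), CH2Cl2, 23 °C
Reagents that add atoms: selenium dioxide (catalytic oxygen carrier), O=[Se]=O; tert-butyl hydroperoxide (terminal oxidant), CC(C)(C)OO
Why: The SeO2 allylic oxidation (ene reaction then [2,3] shift) should oxidise only the E-methyl group of the trisubstituted alkene, because the vinyl group has no allylic hydrogen, and gives the E allylic alcohol that becomes C7.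

Step 3
Reactants: 3 (2E,6R)-2,6-dimethyl-6-(triethylsilyloxy)octa-2,7-dien-1-ol
Product: 4 (2E,6R)-2,6-dimethyl-6-(triethylsilyloxy)octa-2,7-dienal
Conditions: Dess–Martin periodinane, pyridine, CH2Cl2, 0 to 23 °C
Reagents that add atoms: none
Why: Buffered Dess–Martin oxidation of the primary allylic alcohol should give the enal without E/Z isomerisation or loss of the silyl ether.

Step 4
Reactants: 4 (2E,6R)-2,6-dimethyl-6-(triethylsilyloxy)octa-2,7-dienal
Product: 5 (4S,5E,9R)-5,9-dimethyl-9-(triethylsilyloxy)undeca-1,5,10-trien-4-ol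
Conditions: (−)-Ipc2BOMe, CH2=CHCH2MgBr, Et2O, 0 °C; then 4, −78 °C; NaOH, H2O2, 0 °C
Reagents that add atoms: allylmagnesium bromide (allyl group delivered through the allylborane), C=CC[Mg]Br
Why: Brown asymmetric allylboration adds only 1,2 to the enal, and the (+)-α-pinene-derived reagent is expected to attack the si face and set the C7 carbinol as S under reagent control.

Step 5
Reactants: 5 (4S,5E,9R)-5,9-dimethyl-9-(triethylsilyloxy)undeca-1,5,10-trien-4-ol
Product: 6 (4S,5E,9R)-5,9-dimethyl-9-(triethylsilyloxy)undeca-1,5,10-trien-4-yl acrylate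
Conditions: acryloyl chloride, Et3N, CH2Cl2, −20 to 0 °C
Reagents that add atoms: acryloyl chloride, C=CC(=O)Cl
Why: O-Acylation of the secondary alcohol brings in C20 and C10 as the acrylate without touching the C7 stereocentre.

Step 6
Reactants: 6 (4S,5E,9R)-5,9-dimethyl-9-(triethylsilyloxy)undeca-1,5,10-trien-4-yl acrylate
Product: 7 (6S)-6-[(2E,6R)-6-methyl-6-(triethylsilyloxy)octa-2,7-dien-2-yl]-5,6-dihydro-2H-pyran-2-one
Conditions: second-generation Grubbs catalyst RuCl2(=CHPh)(H2IMes)(PCy3) (5 mol %), CH2Cl2, 40 °C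
Reagents that add atoms: none
Why: Ring-closing metathesis of the acrylate and the terminal allyl alkene should form the six-membered unsaturated lactone (the C5=C10 bond), while the trisubstituted alkene and the hindered vinyl group next to the quaternary carbinol stay out of the reaction.

Step 7
Reactants: 8 4-methylpent-1-en-3-one
Product: 9 trimethyl[(4-methylpenta-1,3-dien-3-yl)oxy]silane
Conditions: Me3SiOTf, Et3N, Et2O, 0 °C
Reagents that add atoms: trimethylsilyl triflate, C[Si](C)(C)OS(=O)(=O)C(F)(F)F
Why: Soft enolisation and silylation can only occur at the isopropyl methine, giving the cross-conjugated silyl dienol ether as a storable precursor of the dienolate.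

Step 8
Reactants: 7 (6S)-6-[(2E,6R)-6-methyl-6-(triethylsilyloxy)octa-2,7-dien-2-yl]-5,6-dihydro-2H-pyran-2-one; 9 trimethyl[(4-methylpenta-1,3-dien-3-yl)oxy]silane
Product: 13 (3S,4aR,8aR)-6-(tert-butyldimethylsilyloxy)-5,5-dimethyl-3-[(2E,6R)-6-methyl-6-(triethylsilyloxy)octa-2,7-dien-2-yl]-3,4,4a,5,8,8a-hexahydro-1H-isochromen-1-one, via lithium dienolate 10 (not isolated), via Michael adduct enolate 11 (not isolated), via bicyclic lithium enolate 12 (not isolated)
Conditions: 9, CH3Li, THF, 0 °C; then 7, −78 to −30 °C; then t-BuMe2SiCl, HMPA, −78 to 0 °C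
Reagents that add atoms: tert-butyldimethylsilyl chloride, CC(C)(C)[Si](C)(C)Cl
Why: CH3Li cleaves 9 to the cross-conjugated lithium dienolate 10, whose tetrasubstituted enolate carbon C4 adds in conjugate fashion to C5 of lactone 7; the resulting lactone enolate 11 then adds through C10 to the terminal carbon C1 of the tethered vinyl ketone, giving ketone enolate 12, which is silylated on oxygen. The closest known reaction type is the double Michael reaction (anionic formal Diels–Alder) of kinetic lithium dienolates of enones with unsaturated esters and lactones. Ring A is closed by the second Michael addition as a 6-endo-trig closure onto C1, so the ring carries the C3 oxygen and the C4 gem-dimethyl group from the start. The new C5 stereocentre is set by the C7 side chain, the enolate adding anti to it as in trans-selective conjugate additions to 6-substituted dihydropyranones; C10 forms cis-fused and is erased in step 9. Regiochemistry is fixed by polarity (enolate carbon C4 to the β-carbon C5, α-carbon C10 to the enone terminus C1). The step needs 1,4-addition rather than carbonyl addition or γ-deprotonation of the lactone, which the ester-type acceptor, the unsubstituted β-carbon and low temperature should secure.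

Step 9
Reactants: 13 (3S,4aR,8aR)-6-(tert-butyldimethylsilyloxy)-5,5-dimethyl-3-[(2E,6R)-6-methyl-6-(triethylsilyloxy)octa-2,7-dien-2-yl]-3,4,4a,5,8,8a-hexahydro-1H-isochromen-1-one
Product: 16 (13R)-3-(tert-butyldimethylsilyloxy)-13-(triethylsilyloxy)labda-2,7,14-trien-20-oic acid (5α-H; 9α-H; 10β-carboxyl), via lactone silyl ketene acetal 14 (not isolated), via silyl ester 15 (not isolated)
Conditions: LiN(i-Pr)2, t-BuMe2SiCl, THF/HMPA, −78 °C; then toluene, 105 °C; then K2CO3 (cat.), MeOH/H2O, 0 °C
Reagents that add atoms: none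
Why: Ireland–Claisen rearrangement of the lactone silyl ketene acetal (ring contraction) must pass through a boat-shaped array inside the six-membered lactone, so the O–C7 bond is exchanged for the C9–C10 bond on the same face; this relays C7 (S) to C10 (C20 β, trans ring fusion because the side chain was anti to the C4–C5 bond) and, through the E alkene, to C9 (H α), while creating ring B with the C7=C8 bond.

Step 10
Reactants: 16 (13R)-3-(tert-butyldimethylsilyloxy)-13-(triethylsilyloxy)labda-2,7,14-trien-20-oic acid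
Product: 17 (13R)-3-(tert-butyldimethylsilyloxy)-13-(triethylsilyloxy)labda-2,7,14-trien-20-ol
Conditions: LiAlH4, THF, 0 to 60 °C
Reagents that add atoms: none
Why: Hydride reduction of the neopentyl carboxylic acid to the primary alcohol leaves the silyl enol ether, the silyl ether and the alkenes untouched.

Step 11
Reactants: 17 (13R)-3-(tert-butyldimethylsilyloxy)-13-(triethylsilyloxy)labda-2,7,14-trien-20-ol
Product: 18 (13R)-3-(tert-butyldimethylsilyloxy)-13-(triethylsilyloxy)labda-2,7,14-trien-20-yl acetate
Conditions: Ac2O, pyridine, DMAP (cat.), CH2Cl2, 23 °C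
Reagents that add atoms: acetic anhydride, CC(=O)OC(C)=O
Why: Acetylation of the only free hydroxyl installs the C20 acetate of the target under conditions that the silyl enol ether tolerates.

Step 12
Reactants: 18 (13R)-3-(tert-butyldimethylsilyloxy)-13-(triethylsilyloxy)labda-2,7,14-trien-20-yl acetate
Product: 20 (13R)-20-acetoxy-2α-(tert-butyldimethylsilyloxy)-13-(triethylsilyloxy)labda-7,14-dien-3-one, via silyloxy epoxide 19 (not isolated)
Conditions: dimethyldioxirane (1.05 equiv), acetone/CH2Cl2, −78 °C; then 23 °C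
Reagents that add atoms: dimethyldioxirane, CC1(C)OO1
Why: In this Rubottom oxidation the electron-rich silyl enol ether should be epoxidised faster than the C7=C8 and vinyl alkenes, from the α face away from the axial C20 and 4β-methyl groups, and the 1,4-silyl shift then gives the equatorial (also thermodynamic) 2α-silyloxy ketone.

Step 13
Reactants: 20 (13R)-20-acetoxy-2α-(tert-butyldimethylsilyloxy)-13-(triethylsilyloxy)labda-7,14-dien-3-one
Product: 21 (13R)-20-acetoxy-2α-(tert-butyldimethylsilyloxy)-13-(triethylsilyloxy)labda-7,14-dien-3α-ol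
Conditions: LiBH(s-Bu)3, THF, −78 to −40 °C; AcOH quench at −78 °C
Reagents that add atoms: none
Why: The bulky trialkylborohydride should attack the C3 ketone along the equatorial trajectory (β face), as it does with 2-substituted cyclohexanones and 4,4-dimethyl-3-keto terpenoids, giving the axial 3α-alcohol cis to the 2α-oxygen while the hindered neopentyl acetate survives at low temperature.

Step 14
Reactants: 21 (13R)-20-acetoxy-2α-(tert-butyldimethylsilyloxy)-13-(triethylsilyloxy)labda-7,14-dien-3α-ol
Product: 22 (13R)-20-acetoxylabda-7,14-diene-2α,3α,13-triol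
Conditions: HF·pyridine, pyridine, THF, 0 to 23 °C
Reagents that add atoms: none
Why: Pyridine-buffered fluoride desilylation removes both silyl ethers without acetate migration or ionisation of the tertiary allylic alcohol.

Step 15
Reactants: 22 (13R)-20-acetoxylabda-7,14-diene-2α,3α,13-triol
Product: 23 CNP0171655.1, (13R)-20-acetoxy-2α-[(Z)-2-methylbut-2-enoyloxy]labda-7,14-diene-3α,13-diol
Conditions: angelic acid, 2,4,6-trichlorobenzoyl chloride, Et3N, toluene, 23 °C; then 22, toluene, 75 °C
Reagents that add atoms: angelic acid, C/C=C(/C)C(=O)O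
Why: Yamaguchi-type mixed-anhydride esterification without DMAP should keep the Z geometry of the angelate and acylate only the equatorial 2α-OH, since the axial neopentyl 3α-OH and the tertiary 13-OH are too hindered.

## Compound list

1 | (R)-(−)-linalool, (3R)-3,7-dimethylocta-1,6-dien-3-ol | C=C[C@](C)(O)CCC=C(C)C | starting material
2 | (R)-linalool triethylsilyl ether | C=C[C@](C)(O[Si](CC)(CC)CC)CCC=C(C)C | intermediate
3 | (2E,6R)-2,6-dimethyl-6-(triethylsilyloxy)octa-2,7-dien-1-ol | C=C[C@](C)(O[Si](CC)(CC)CC)CC/C=C(\C)CO | intermediate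
4 | (2E,6R)-2,6-dimethyl-6-(triethylsilyloxy)octa-2,7-dienal | C=C[C@](C)(O[Si](CC)(CC)CC)CC/C=C(\C)C=O | intermediate
5 | (4S,5E,9R)-5,9-dimethyl-9-(triethylsilyloxy)undeca-1,5,10-trien-4-ol | C=CC[C@H](O)/C(C)=C/CC[C@@](C)(O[Si](CC)(CC)CC)C=C | intermediate
6 | (4S,5E,9R)-5,9-dimethyl-9-(triethylsilyloxy)undeca-1,5,10-trien-4-yl acrylate | C=CC(=O)O[C@@H](CC=C)/C(C)=C/CC[C@@](C)(O[Si](CC)(CC)CC)C=C | intermediate
7 | (6S)-6-[(2E,6R)-6-methyl-6-(triethylsilyloxy)octa-2,7-dien-2-yl]-5,6-dihydro-2H-pyran-2-one | O=C1C=CC[C@H](O1)/C(C)=C/CC[C@@](C)(O[Si](CC)(CC)CC)C=C | intermediate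
8 | 4-methylpent-1-en-3-one (isopropyl vinyl ketone) | C=CC(=O)C(C)C | starting material
9 | trimethyl[(4-methylpenta-1,3-dien-3-yl)oxy]silane | C=CC(O[Si](C)(C)C)=C(C)C | intermediate
10 | lithium 4-methylpenta-1,3-dien-3-olate (cross-conjugated dienolate) | [Li]OC(C=C)=C(C)C | intermediate
11 | lithium enolate of the lactone carrying the 2-methyl-3-oxopent-4-en-2-yl group at C5, anti to the C7 side chain | C=CC(=O)C(C)(C)[C@@H]1C[C@@H](/C(C)=C/CC[C@@](C)(O[Si](CC)(CC)CC)C=C)OC(O[Li])=C1 | intermediate
12 | lithium enolate (C2=C3–OLi) of the cis-fused bicyclic keto lactone | O=C1O[C@H](/C(C)=C/CC[C@@](C)(O[Si](CC)(CC)CC)C=C)C[C@H]2C(C)(C)C(O[Li])=CC[C@@H]12 | intermediate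
13 | (3S,4aR,8aR)-6-(tert-butyldimethylsilyloxy)-5,5-dimethyl-3-[(2E,6R)-6-methyl-6-(triethylsilyloxy)octa-2,7-dien-2-yl]-3,4,4a,5,8,8a-hexahydro-1H-isochromen-1-one (H-3 trans to H-4a, cis ring fusion) | O=C1O[C@H](/C(C)=C/CC[C@@](C)(O[Si](CC)(CC)CC)C=C)C[C@H]2C(C)(C)C(O[Si](C)(C)C(C)(C)C)=CC[C@@H]12 | intermediate
14 | tert-butyldimethylsilyl ketene acetal of lactone 13 (C10=C20) | CC(C)(C)[Si](C)(C)OC1=C2CC=C(O[Si](C)(C)C(C)(C)C)C(C)(C)[C@@H]2C[C@@H](/C(C)=C/CC[C@@](C)(O[Si](CC)(CC)CC)C=C)O1 | intermediate
15 | tert-butyldimethylsilyl ester of acid 16 | C=C[C@](C)(O[Si](CC)(CC)CC)CC[C@H]1C(C)=CC[C@H]2C(C)(C)C(O[Si](C)(C)C(C)(C)C)=CC[C@]12C(=O)O[Si](C)(C)C(C)(C)C | intermediate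
16 | (13R)-3-(tert-butyldimethylsilyloxy)-13-(triethylsilyloxy)labda-2,7,14-trien-20-oic acid (5α-H, 9α-H, 10β-CO2H) | C=C[C@](C)(O[Si](CC)(CC)CC)CC[C@H]1C(C)=CC[C@H]2C(C)(C)C(O[Si](C)(C)C(C)(C)C)=CC[C@]12C(=O)O | intermediate
17 | (13R)-3-(tert-butyldimethylsilyloxy)-13-(triethylsilyloxy)labda-2,7,14-trien-20-ol | C=C[C@](C)(O[Si](CC)(CC)CC)CC[C@H]1C(C)=CC[C@H]2C(C)(C)C(O[Si](C)(C)C(C)(C)C)=CC[C@]12CO | intermediate
18 | (13R)-3-(tert-butyldimethylsilyloxy)-13-(triethylsilyloxy)labda-2,7,14-trien-20-yl acetate | C=C[C@](C)(O[Si](CC)(CC)CC)CC[C@H]1C(C)=CC[C@H]2C(C)(C)C(O[Si](C)(C)C(C)(C)C)=CC[C@]12COC(C)=O | intermediate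
19 | 2α,3α-epoxide of 18 (3-silyloxy oxirane) | C=C[C@](C)(O[Si](CC)(CC)CC)CC[C@H]1C(C)=CC[C@H]2C(C)(C)[C@]3(O[Si](C)(C)C(C)(C)C)O[C@@H]3C[C@]12COC(C)=O | intermediate
20 | (13R)-20-acetoxy-2α-(tert-butyldimethylsilyloxy)-13-(triethylsilyloxy)labda-7,14-dien-3-one | C=C[C@](C)(O[Si](CC)(CC)CC)CC[C@H]1C(C)=CC[C@H]2C(C)(C)C(=O)[C@H](O[Si](C)(C)C(C)(C)C)C[C@]12COC(C)=O | intermediate
21 | (13R)-20-acetoxy-2α-(tert-butyldimethylsilyloxy)-13-(triethylsilyloxy)labda-7,14-dien-3α-ol | C=C[C@](C)(O[Si](CC)(CC)CC)CC[C@H]1C(C)=CC[C@H]2C(C)(C)[C@H](O)[C@H](O[Si](C)(C)C(C)(C)C)C[C@]12COC(C)=O | intermediate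
22 | (13R)-20-acetoxylabda-7,14-diene-2α,3α,13-triol | C=C[C@](C)(O)CC[C@H]1C(C)=CC[C@H]2C(C)(C)[C@H](O)[C@H](O)C[C@]12COC(C)=O | intermediate
23 | CNP0171655.1, (13R)-20-acetoxy-2α-angeloyloxylabda-7,14-diene-3α,13-diol | C=C[C@](C)(O)CC[C@H]1C(C)=CC[C@H]2C(C)(C)[C@H](O)[C@H](OC(=O)/C(C)=C\C)C[C@]12COC(C)=O | target

## Step count and risks

Total step count: 15. Longest linear sequence: 14 steps (steps 1–6 and 8–15 from (R)-linalool); step 7 is a one-step side branch.

Steps most likely to fail:

Step 8 (key step). The vinyl ketone dienolate may oligomerise, the hindered enolate may deprotonate the lactone at the γ-position and open the ring, or the transient enone may be consumed before the second bond closes.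

Step 9. The boat-shaped rearrangement may not reach the congested C10, so that the ketene acetal is lost by desilylation or ketene formation instead of closing the C9–C10 bond. The fallback sets out from 13 and returns at 17. NaOMe in MeOH would open the lactone to hydroxy ester F1, which would be acylated with methyl chloroformate and pyridine to allylic carbonate F2. Pd(PPh3)4 (zerovalent palladium) with the zinc ester enolate made from LiN(SiMe3)2 and ZnCl2 would effect an intramolecular allylic alkylation (Tsuji–Trost). The six-membered ring forms by attack at C9; ionisation and attack both occur anti to the metal, so the overall stereochemical course matches that of the rearrangement. This gives methyl ester F3, which LiAlH4 would reduce to 17.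

Step 12. Chemoselectivity may be lost by competing epoxidation of the ring B alkene, or the silyloxy epoxide may open in other ways. The fallback sets out from 18 and returns at 20 without any epoxidising agent. Bu4NF buffered with AcOH at 0 °C would cleave the enol ether to ketone F4. KN(SiMe3)2 followed by 2-(phenylsulfonyl)-3-phenyloxaziridine would hydroxylate the only enolisable position from the α face to give hydroxy ketone F5. t-BuMe2SiOTf and 2,6-lutidine would then give 20.

Further compounds

F1 | step 9 | hydroxy ester (ring-opened lactone, C20 methyl ester, free C7 alcohol) | COC(=O)[C@@H]1CC=C(O[Si](C)(C)C(C)(C)C)C(C)(C)[C@@H]1C[C@H](O)/C(C)=C/CC[C@@](C)(O[Si](CC)(CC)CC)C=C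
F2 | step 9 | allylic methyl carbonate of F1 | COC(=O)[C@@H]1CC=C(O[Si](C)(C)C(C)(C)C)C(C)(C)[C@@H]1C[C@H](OC(=O)OC)/C(C)=C/CC[C@@](C)(O[Si](CC)(CC)CC)C=C
F3 | step 9 | methyl ester of acid 16 | C=C[C@](C)(O[Si](CC)(CC)CC)CC[C@H]1C(C)=CC[C@H]2C(C)(C)C(O[Si](C)(C)C(C)(C)C)=CC[C@]12C(=O)OC
F4 | step 12 | (13R)-20-acetoxy-13-(triethylsilyloxy)labda-7,14-dien-3-one | C=C[C@](C)(O[Si](CC)(CC)CC)CC[C@H]1C(C)=CC[C@H]2C(C)(C)C(=O)CC[C@]12COC(C)=O
F5 | step 12 | (13R)-20-acetoxy-2α-hydroxy-13-(triethylsilyloxy)labda-7,14-dien-3-one | C=C[C@](C)(O[Si](CC)(CC)CC)CC[C@H]1C(C)=CC[C@H]2C(C)(C)C(=O)[C@H](O)C[C@]12COC(C)=O
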